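## Structural features

The target 18 is a 1,4-naphthoquinone: benzo ring A (C4a, C5–C8, C8a) is fused to quinone ring B (C1–C4), and a 3,4-dimethoxyphenyl ring C is bonded through C1' to C8. Methoxy groups sit on C2 (a vinylogous ester in ring B), on C6, and on C3' and C4'. The pattern is unsymmetrical, because the carbonyl next to the C2 methoxy carbon (C1) is also the one peri to C8, so the oxygenation of rings A and B has to be set regiochemically. The target has no stereocentre; the only stereocentres on the route are the two adjacent ring-C carbons of the cycloadduct 15, and both are erased on aromatization. The fragile part is the methoxyquinone, which is a dienophile, a Michael acceptor at C3, open to addition–elimination at C2 and easily reduced. It is therefore revealed last from an aromatic hydroquinone dimethyl ether, and the two enol ethers of the unfinished ring C tolerate only neutral or basic handling. The real difficulty is the C8–C1' bond, since C8 is peri to the C1 oxygen and an aryl–aryl coupling there is crowded. The key step exploits the fact that the C2'–C3'(OMe)–C4'(OMe)–C5' edge of ring C is a 2,3-dimethoxybutadiene and that C1'–C6' can be carried on C8 as a nitrovinyl group, so ring C is grown on C8 and not coupled to it.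

## Logic of the disconnections

18 from 17. No skeletal bond is cut; the C1 and C4 carbonyls are traced back to two O–CH3 bonds. A quinone would be the best dienophile and electrophile in every earlier step, whereas the aromatic ether is inert. The gain is that all six oxygens become the same robust methyl ether and the end is a single oxidation. The demand is that this oxidation takes the para pair O1/O4 in preference to the ortho pair O1/O2 and leaves ring C and the C2 methoxy group alone.

17 from 16 from 15. Again no skeletal bond is cut; ring C is taken back by two hydrogens to 16 and by HNO2 to 15. This turns an aryl ring into a cyclohexene with an acceptor next to the junction carbon, which is the retron of a [4+2] cycloaddition. The biaryl problem becomes an alkene problem. The demand is that elimination and dehydrogenation run without acid, because ring C holds two enol ethers until it is aromatic; the stereocentres of 15 need no control.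

15 from 13 and 14. The bonds C1'–C2' and C5'–C6' are cut. Cutting here leaves the C8–C1' bond in place as the bond from C8 to a former aldehyde carbon, so it is never formed by coupling. Ring C reduces to the symmetric, purchasable 14 and a two-carbon acceptor on C8. The demand is that the nitroalkene of 13 is the only 2π partner, reacts thermally despite the peri methoxy group, and that no acid is present.

13 from 10 and 11. The C1'=C6' double bond is cut. A nitroaldol condensation is the direct way to a conjugated nitroalkene, and it reduces the side chain to a one-carbon reagent and an aldehyde. The demand is condensation at a peri-flanked aldehyde with (E) geometry, which is the thermodynamic outcome.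

10 from 9 from 8. No C–C bond is cut; only the oxidation level of the carbon on C8 changes. The ring-A construction delivers this carbon as an ester, and full reduction followed by a mild benzylic oxidation is more reliable than a partial reduction. The demand is only compatibility with the aryl ethers.

8 from 7. The O–CH3 bonds at O1, O4 and O6 are cut, with the O6–Si bond exchanged in the same operation. The annulation delivers ring B at the hydroquinone level, so no redox step lies between annulation and the protected arene. The demand is exclusion of air and methylation of the hindered O1, which lies peri to the ester. A methyl ester is chosen so that any peri-lactone reopened by methoxide returns the same ester.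

7 from 2 and 4. The bonds C8–C8a and C4a–C5 are cut, so ring A is made by a [4+2] cycloaddition on the brominated double bond of 4. This places the ester carbon on C8 and the oxygen on C6, and keeps the methoxy group of 4 as the C2 methoxy group. The bromine steers the regiochemistry and then leaves as HBr, so that tautomerization gives the naphthalene at the correct oxidation level. The demand is that the CH2 terminus of 2 bonds to the unsubstituted carbon of that double bond, and that no oxidant remains when the diol forms.

2 from 1, and 4 from 3. In 2 the O–Si bond is cut, which leads to 1, whose methyl group is its only enolizable position. In 4 the C4 carbonyl oxygen is removed, which leads to 3, whose ortho positions are blocked and whose para position is free. Both are one step from purchasable materials, and the only demand is para selectivity in the oxidation of 3.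

## Other disconnections considered

Alternative 1: The cut removes C4a–C8a, C5–C6 and C7–C8 together, so ring A is assembled from three alkyne units and ring B is closed by the tether. In the forward direction the 1,7-diyne A1 and methoxyethyne A2 would be cyclotrimerized with (C5Me5)RuCl(cod) to the tetralin A3.
- In its favour:
  - Ring C is already bonded to the alkyne carbon that becomes C8, so no peri coupling is needed. This is equal to the chosen plan.
  - Two rings close in one operation, which is better than the chosen plan.
  - The C2 methoxy group sits on an sp3 carbon of the tether, so its position next to C1 is not a matter of selectivity. This is better than the chosen plan, which relies on cycloaddition regiochemistry and a para-selective final oxidation.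
- Against it:
  - A2 is volatile and prone to polymerization and hydration.
  - A tether that closes a six-membered ring cyclizes at ruthenium more slowly than the usual five-membered case.
  - The meta relation between the C6 methoxy group and the C8 aryl group follows the normal preference of this catalyst for terminal alkynes, but for an alkoxyalkyne that is an extrapolation.
  - A1 carries three stereocentres that serve no purpose and make every intermediate a mixture of diastereomers.
- Mechanism: a metal-mediated oxidative cyclization, insertion and reductive elimination, sensitive to coordination by the many ether oxygens. The chosen key step is a catalyst-free pericyclic reaction.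
- Step economy: A3 still needs two desilylations, oxidation of both carbinol carbons and dehydrogenation, and A1 needs two alkynylations of a differentiated four-carbon unit. The total is expected to equal or exceed the eleven steps of the chosen plan.

Alternative 2: The cut removes C1–C2 and C3–C4, so ring B is annulated onto a phthalide that already holds rings A and C. In the forward direction the anion of the sulfonylphthalide A4, formed with LiOC(CH3)3, would add to the beta carbon of methyl 2-methoxyacrylate A5. The ester enolate would then attack the lactone carbonyl, and loss of the sulfinate leaving group would give the racemic diketo ester A6.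
- In its favour:
  - The polarity of the two partners fixes the methoxy-bearing carbon next to C1 without regiochemical doubt, which is better than the chosen plan.
  - After the annulation only ester cleavage with decarboxylation and a mild oxidation remain, with no strong oxidant near ring C. This is better than the tetravalent cerium step.
  - The plan is convergent.
- Against it:
  - A4 must carry ring C ortho to the lactone carbonyl, so an aryl–aryl coupling next to a substituted carbon returns. It is less crowded than a naphthalene peri position, but it is the operation the chosen plan avoids.
  - The ring-closing acyl substitution attacks that same flanked carbonyl with a fully substituted enolate carbon and creates a quaternary centre.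
  - A5 is a weak acceptor because of its alpha donor.
  - Because C2 of A6 is quaternary, the product cannot aromatize, so the usual driving force is missing and the non-enolizable beta-keto ester is open to retro-Claisen cleavage.
- Mechanism: an anionic Michael–Dieckmann sequence with two reversible steps before the irreversible loss of sulfinate, against one concerted cycloaddition.
- Step economy: A4 should need about six steps, giving about nine to ten in total. This is equal to or slightly shorter than the chosen plan.

Alternative 3: The cut removes C1–C2 and C2–C3, so C2 is inserted as a one-carbon unit into an indanone. In the forward direction the silyl enol ether A8 of the indanone A7 would take up dibromocarbene (from CHBr3 and KOC(CH3)3) at its enol ether double bond. Ring opening with loss of bromide would give the 2-bromo-1-naphthol A9.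
- In its favour:
  - It is the shortest plan on paper, which is better on step economy. From A9, oxidation at the free C4 and exchange of bromide for methoxide by addition–elimination would complete 18.
  - The position of the C2 substituent is fixed by the mechanism. This is equal to or better than the chosen plan.
  - Indanone chemistry is robust.
- Against it:
  - Ring C must sit on C7 of A7, ortho to the carbonyl. That requires either a cross-coupling there or a Friedel–Crafts closure that has to choose between two ortho positions.
  - The carbene is generated with a strong base that also cleaves silyl enol ethers.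
  - The carbene is an electrophile facing two electron-rich arenes and, once A9 forms, a naphtholate that can react in the Reimer–Tiemann manner.
  - The aryl group on the neighbouring peri carbon shields the reacting enol ether.
- Mechanism: carbene addition followed by disrotatory opening of a cyclopropyl cation, which is less predictable on this crowded substrate than a [4+2] cycloaddition.
- Structure: both plans end with an oxidation of an electron-rich biaryl, so they are equal on that point.

Key step: step 8

Assumption: rotation about the C8–C1' bond is taken as fast at room temperature (ring C has no ortho substituent), so the target needs no axial descriptor.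
Assumption: the dienoate is used as its methyl ester, so that direct O-methylation, ester exchange and methoxide opening of a peri-lactone all give the same ester in step 4.

## Route

Step 1
Reactants: 1 methyl (2E)-4-oxopent-2-enoate
Product: 2 methyl (2E)-4-[(tert-butyldimethylsilyl)oxy]penta-2,4-dienoate
Conditions: TBSOTf, Et3N, CH2Cl2, 0 °C
Reagents that add atoms: tert-butyldimethylsilyl trifluoromethanesulfonate, CC(C)(C)[Si](C)(C)OS(=O)(=O)C(F)(F)F
Why: Silyl enol ether formation by soft enolization; the methyl group is the only enolizable position of the ketone, so O-silylation and deprotonation give the 2-silyloxydiene, and the (E)-alkene is not touched.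

Step 2
Reactants: 3 2-bromo-6-methoxyphenol
Product: 4 2-bromo-6-methoxy-1,4-benzoquinone
Conditions: K2[ON(SO3)2] (2.2 equiv), KH2PO4, H2O/acetone, 0 °C to rt
Reagents that add atoms: potassium nitrosodisulfonate, [K+].[K+].[O]N(S(=O)(=O)[O-])S(=O)(=O)[O-]
Why: Teuber oxidation of a phenol; both ortho positions are blocked and the para position is free, so the phenoxyl radical is trapped at C4 by a second nitroxyl radical and collapses to the para-quinone.

Step 3
Reactants: 2 methyl (2E)-4-[(tert-butyldimethylsilyl)oxy]penta-2,4-dienoate, 4 2-bromo-6-methoxy-1,4-benzoquinone
Product: 7 methyl 3-[(tert-butyldimethylsilyl)oxy]-5,8-dihydroxy-7-methoxy-1-naphthoate, via bromo cycloadduct 5 (not isolated), via dihydronaphthoquinone 6 (not isolated)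
Conditions: 2 (1.1 equiv), toluene, 80 °C, argon; then Et3N, degassed, 0 °C to rt; used directly in step 4
Reagents that add atoms: none
Why: Diels–Alder reaction of a 2-silyloxydiene with a bromoquinone, then E1cB loss of HBr and enolization: the CH2 terminus of 2 (largest HOMO coefficient) bonds to the unsubstituted carbon of the brominated double bond, which is beta to the carbonyl not deactivated by the methoxy group, so the ester lands on C8 next to the C1 oxygen and the silyloxy group on C6. The endo adduct 5 loses HBr to 6, whose C5 and C8 hydrogens move to the quinone oxygens and give the aromatic diol 7 without change of oxidation level; Et3N is added only after 4 is consumed, so that 7 is not oxidized by it.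

Step 4
Reactants: 7 methyl 3-[(tert-butyldimethylsilyl)oxy]-5,8-dihydroxy-7-methoxy-1-naphthoate
Product: 8 methyl 3,5,7,8-tetramethoxy-1-naphthoate
Conditions: MeI (excess), K2CO3, DMF/MeOH, degassed, argon, rt to 40 °C
Reagents that add atoms: iodomethane, CI
Why: Williamson O-methylation with desilylation in the same flask: K2CO3 in methanol cleaves the aryl silyl ether and the three aryloxides are methylated by MeI with exclusion of air. Should O1 attack the peri ester, methoxide reopens the lactone to the same methyl ester, so every pathway ends at 8.

Step 5
Reactants: 8 methyl 3,5,7,8-tetramethoxy-1-naphthoate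
Product: 9 (3,5,7,8-tetramethoxynaphthalen-1-yl)methanol
Conditions: LiAlH4, THF, 0 °C to rt
Reagents that add atoms: none
Why: LiAlH4 reduction of an aromatic ester to the benzylic alcohol; the aryl methyl ethers are inert and the small hydride reaches the peri-flanked carbonyl.

Step 6
Reactants: 9 (3,5,7,8-tetramethoxynaphthalen-1-yl)methanol
Product: 10 3,5,7,8-tetramethoxy-1-naphthaldehyde
Conditions: MnO2 (activated, excess), CH2Cl2, rt
Reagents that add atoms: none
Why: Heterogeneous MnO2 oxidation of a benzylic alcohol, which stops at the aldehyde and does not attack the electron-rich ring.

Step 7
Reactants: 10 3,5,7,8-tetramethoxy-1-naphthaldehyde, 11 nitromethane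
Product: 13 (E)-1,2,4,6-tetramethoxy-8-(2-nitrovinyl)naphthalene, via nitro alcohol 12 (not isolated)
Conditions: MeNO2 (solvent), NH4OAc, 95 °C
Reagents that add atoms: none
Why: Henry (nitroaldol) condensation: the nitronate of 11 adds to the aldehyde and the nitro alcohol 12 loses water under the ammonium acetate conditions to the conjugated (E)-nitroalkene, the thermodynamically preferred isomer.

Step 8
Reactants: 13 (E)-1,2,4,6-tetramethoxy-8-(2-nitrovinyl)naphthalene, 14 2,3-dimethoxybuta-1,3-diene
Product: 15 trans-1,2-dimethoxy-4-nitro-5-(3,5,7,8-tetramethoxynaphthalen-1-yl)cyclohex-1-ene, racemic, (4R,5S) and (4S,5R)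
Conditions: 14 (4 equiv), BHT (cat.), toluene, 115 °C, sealed tube, argon
Reagents that add atoms: none
Why: Thermal Diels–Alder reaction of a nitroalkene: a concerted, asynchronous, normal-electron-demand [4+2] cycloaddition between the LUMO of the nitrovinyl group of 13 and the HOMO of the s-cis form of 14, suprafacial on both partners, forms C1'–C2' and C5'–C6'. The closest known reaction type is the cycloaddition of beta-nitrostyrenes to 2,3-dialkyl- and 2,3-dialkoxybutadienes, whose adducts are converted to biaryls by loss of HNO2 and dehydrogenation. Ring C, a six-membered carbocycle, is closed intermolecularly by the cycloaddition itself, both bonds in one event, so no separate cyclization of a tethered chain is involved. The two new stereocentres (the nitro-bearing C4 and the naphthyl-bearing C5 of the cyclohexene) are set trans because the (E) geometry of 13 is transferred stereospecifically; with an achiral diene and no catalyst the product is racemic, and endo or exo approach gives the same compound because 14 has no terminal substituents. The step needs chemoselectivity and periselectivity only: ring B is an aromatic hydroquinone dimethyl ether and offers no second dienophile, and the symmetric diene removes any regiochemical question. No Lewis acid is used, so that the nitro group does not act as a heterodiene toward an enol ether double bond of 14 and the diene is not hydrolysed; BHT suppresses radical polymerization of the excess diene. The peri methoxy group twists the nitrovinyl group out of the naphthalene plane, which weakens donation from the electron-rich ring and keeps the alkene electrophilic, while the reacting carbons stay accessible above and below that plane.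

Step 9
Reactants: 15 trans-1,2-dimethoxy-4-nitro-5-(3,5,7,8-tetramethoxynaphthalen-1-yl)cyclohex-1-ene
Product: 16 8-(4,5-dimethoxycyclohexa-2,4-dien-1-yl)-1,2,4,6-tetramethoxynaphthalene (racemic)
Conditions: DBU (3 equiv), toluene, 80 °C, argon
Reagents that add atoms: none
Why: Base-induced elimination of HNO2: in the conformer with an axial nitro group DBU removes the anti allylic hydrogen of the neighbouring CH2 and nitrite leaves, giving the conjugated diene, while reversible nitronate formation is unproductive and the basic medium protects the enol ethers. The nitro-bearing stereocentre is lost here, and a double-bond isomer of 16 would serve equally in step 10.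

Step 10
Reactants: 16 8-(4,5-dimethoxycyclohexa-2,4-dien-1-yl)-1,2,4,6-tetramethoxynaphthalene
Product: 17 8-(3,4-dimethoxyphenyl)-1,2,4,6-tetramethoxynaphthalene
Conditions: DDQ (1.1 equiv), NaHCO3, toluene, 0 °C to rt
Reagents that add atoms: none
Why: DDQ dehydrogenation of a cyclohexadiene: hydride abstraction from the allylic and benzylic C–H followed by proton loss gives aromatic ring C, and NaHCO3 buffers the acidic hydroquinone by-product. The last stereocentre disappears.

Step 11
Reactants: 17 8-(3,4-dimethoxyphenyl)-1,2,4,6-tetramethoxynaphthalene
Product: 18 8-(3,4-dimethoxyphenyl)-2,6-dimethoxynaphthalene-1,4-dione (CNP0128574.0)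
Conditions: (NH4)2Ce(NO3)6 (2.5 equiv), MeCN/H2O, 0 °C
Reagents that add atoms: water, O
Why: Oxidative demethylation of a hydroquinone dimethyl ether by tetravalent cerium: two one-electron oxidations of the most electron-rich ring with attack of water at C1 and C4 release two molecules of methanol and give the para-quinone. The C2 methoxy group remains as a vinylogous ester, and the less electron-rich ring C is not oxidized at 0 °C with a small excess of oxidant.

## Compound list

1 | methyl (2E)-4-oxopent-2-enoate | CC(=O)/C=C/C(=O)OC | starting material
2 | methyl (2E)-4-[(tert-butyldimethylsilyl)oxy]penta-2,4-dienoate | C=C(O[Si](C)(C)C(C)(C)C)/C=C/C(=O)OC | intermediate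
3 | 2-bromo-6-methoxyphenol | COc1cccc(Br)c1O | starting material
4 | 2-bromo-6-methoxy-1,4-benzoquinone (2-bromo-6-methoxycyclohexa-2,5-diene-1,4-dione) | COC1=CC(=O)C=C(Br)C1=O | intermediate
5 | methyl 8a-bromo-3-[(tert-butyldimethylsilyl)oxy]-7-methoxy-5,8-dioxo-1,4,4a,5,8,8a-hexahydronaphthalene-1-carboxylate, racemic endo adduct (cis ring fusion, H at C4a cis to Br, ester at C1 trans to Br) | COC(=O)[C@H]1C=C(O[Si](C)(C)C(C)(C)C)C[C@H]2C(=O)C=C(OC)C(=O)[C@@]12Br | intermediate (not isolated)
6 | methyl 3-[(tert-butyldimethylsilyl)oxy]-7-methoxy-5,8-dioxo-1,4,5,8-tetrahydronaphthalene-1-carboxylate (racemic) | COC(=O)C1C=C(O[Si](C)(C)C(C)(C)C)CC2=C1C(=O)C(OC)=CC2=O | intermediate (not isolated)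
7 | methyl 3-[(tert-butyldimethylsilyl)oxy]-5,8-dihydroxy-7-methoxy-1-naphthoate | COC(=O)c1cc(O[Si](C)(C)C(C)(C)C)cc2c(O)cc(OC)c(O)c12 | intermediate
8 | methyl 3,5,7,8-tetramethoxy-1-naphthoate | COC(=O)c1cc(OC)cc2c(OC)cc(OC)c(OC)c12 | intermediate
9 | (3,5,7,8-tetramethoxynaphthalen-1-yl)methanol | OCc1cc(OC)cc2c(OC)cc(OC)c(OC)c12 | intermediate
10 | 3,5,7,8-tetramethoxy-1-naphthaldehyde | O=Cc1cc(OC)cc2c(OC)cc(OC)c(OC)c12 | intermediate
11 | nitromethane | C[N+](=O)[O-] | starting material
12 | 2-nitro-1-(3,5,7,8-tetramethoxynaphthalen-1-yl)ethan-1-ol (racemic) | OC(C[N+](=O)[O-])c1cc(OC)cc2c(OC)cc(OC)c(OC)c12 | intermediate (not isolated)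
13 | (E)-1,2,4,6-tetramethoxy-8-(2-nitrovinyl)naphthalene | COc1cc(OC)c2cc(OC)cc(/C=C/[N+](=O)[O-])c2c1OC | intermediate
14 | 2,3-dimethoxybuta-1,3-diene | C=C(OC)C(OC)=C | starting material
15 | trans-1,2-dimethoxy-4-nitro-5-(3,5,7,8-tetramethoxynaphthalen-1-yl)cyclohex-1-ene, racemic; (4R,5S) enantiomer drawn | COC1=C(OC)C[C@@H]([N+](=O)[O-])[C@H](c2cc(OC)cc3c(OC)cc(OC)c(OC)c23)C1 | intermediate
16 | 8-(4,5-dimethoxycyclohexa-2,4-dien-1-yl)-1,2,4,6-tetramethoxynaphthalene (racemic) | COC1=C(OC)C=CC(c2cc(OC)cc3c(OC)cc(OC)c(OC)c23)C1 | intermediate
17 | 8-(3,4-dimethoxyphenyl)-1,2,4,6-tetramethoxynaphthalene | COc1ccc(-c2cc(OC)cc3c(OC)cc(OC)c(OC)c23)cc1OC | intermediate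
18 | 8-(3,4-dimethoxyphenyl)-2,6-dimethoxynaphthalene-1,4-dione | COC1=CC(=O)c2cc(OC)cc(-c3ccc(OC)c(OC)c3)c2C1=O | target

## Step count and least certain steps

Total step count: 11. Longest linear sequence: 10 steps (steps 1 and 3 to 11; step 2 prepares the second partner of step 3).

Step 8 (key step). The most likely failure is a slow cycloaddition at the crowded, donor-substituted nitroalkene. Thermal oligomerization of 14 and hetero-cycloaddition through an oxygen of the nitro group would then take over. The fallback gives up ring construction and attaches ring C intact, at the price of the peri coupling that the plan was designed to avoid. It sets out from 10. Baeyer–Villiger oxidation with mCPBA (NaHCO3, CH2Cl2) should give 3,5,7,8-tetramethoxynaphthalen-1-yl formate F1. Methanolysis (K2CO3, MeOH) should give 3,5,7,8-tetramethoxynaphthalen-1-ol F2, and Tf2O with pyridine should give 3,5,7,8-tetramethoxynaphthalen-1-yl trifluoromethanesulfonate F3. Suzuki–Miyaura coupling of F3 with (3,4-dimethoxyphenyl)boronic acid (Pd(OAc)2, 2-dicyclohexylphosphino-2',6'-dimethoxybiphenyl, K3PO4, toluene/H2O, 100 °C) comes back to the route at 17.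

Step 3. The most likely failure is electron and hydrogen exchange between the newly formed naphthalenediol and unconsumed 4, together with air oxidation during handling. The material would then be spread over two oxidation levels. The fallback sets out from 2 and 4 and drives the oxidation to completion on purpose, with a second equivalent of 4 and Et3N. The air-stable methyl 3-[(tert-butyldimethylsilyl)oxy]-7-methoxy-5,8-dioxo-5,8-dihydronaphthalene-1-carboxylate F4 is isolated. Reduction of F4 with Na2S2O4 (EtOAc/H2O) returns to the route at 7, which is formed in the flask and methylated at once as in step 4.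

Step 4. The most likely failure is acyl transfer from the C8 ester to the hindered peri aryloxide O1, which closes a lactone faster than O1 is methylated; air oxidation of the diol is the second risk. The fallback accepts the lactone and sets out from 7. With KF, MeI and K2CO3 in DMF without methanol, O4 and O6 are methylated and the peri-lactone 4,6,8-trimethoxy-2H-naphtho[1,8-bc]furan-2-one F5 is taken as the product. LiAlH4 opens it to 8-(hydroxymethyl)-2,4,6-trimethoxynaphthalen-1-ol F6. MeI and K2CO3 in acetone then methylate only the phenol, and the route is rejoined at 9.

Step 9. The most likely failure is deprotonation alpha to the nitro group in place of beta-elimination, with epimerization or return of starting material, because the beta hydrogens are only allylic or benzylic. The fallback removes the nitro group by a radical chain and sets out from 15. Bu3SnH and AIBN in toluene at 110 °C should give 8-(3,4-dimethoxycyclohex-3-en-1-yl)-1,2,4,6-tetramethoxynaphthalene F7. DDQ (2.2 equiv, NaHCO3, toluene) dehydrogenates F7 twice, and the route is rejoined at 17.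

Step 11. The most likely failure is oxidative demethylation across the ortho pair O1/O2 (ortho-quinone formation) and over-oxidation of the electron-rich ring C. The fallback replaces the chemical oxidant by electrolysis and sets out from 17. Anodic oxidation in methanolic KOH (platinum anode, 0 °C) should add methoxide at C1 and C4 and give the quinone bisketal 8-(3,4-dimethoxyphenyl)-1,1,2,4,4,6-hexamethoxy-1,4-dihydronaphthalene F8. Hydrolysis of F8 with aqueous acetic acid in acetone comes back at 18.

## Further compounds

F1 | step 8 | 3,5,7,8-tetramethoxynaphthalen-1-yl formate | O=COc1cc(OC)cc2c(OC)cc(OC)c(OC)c12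
F2 | step 8 | 3,5,7,8-tetramethoxynaphthalen-1-ol | Oc1cc(OC)cc2c(OC)cc(OC)c(OC)c12
F3 | step 8 | 3,5,7,8-tetramethoxynaphthalen-1-yl trifluoromethanesulfonate | FC(F)(F)S(=O)(=O)Oc1cc(OC)cc2c(OC)cc(OC)c(OC)c12
F4 | step 3 | methyl 3-[(tert-butyldimethylsilyl)oxy]-7-methoxy-5,8-dioxo-5,8-dihydronaphthalene-1-carboxylate | COC(=O)c1cc(O[Si](C)(C)C(C)(C)C)cc2C(=O)C=C(OC)C(=O)c12
F5 | step 4 | 4,6,8-trimethoxy-2H-naphtho[1,8-bc]furan-2-one | O=C1Oc2c(OC)cc(OC)c3cc(OC)cc1c23
F6 | step 4 | 8-(hydroxymethyl)-2,4,6-trimethoxynaphthalen-1-ol | OCc1cc(OC)cc2c(OC)cc(OC)c(O)c12
F7 | step 9 | 8-(3,4-dimethoxycyclohex-3-en-1-yl)-1,2,4,6-tetramethoxynaphthalene (racemic) | COC1=C(OC)CC(c2cc(OC)cc3c(OC)cc(OC)c(OC)c23)CC1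
F8 | step 11 | 8-(3,4-dimethoxyphenyl)-1,1,2,4,4,6-hexamethoxy-1,4-dihydronaphthalene | COC1=CC(OC)(OC)c2cc(OC)cc(-c3ccc(OC)c(OC)c3)c2C1(OC)OC
A1 | alternative 1 | 3,6-bis[(tert-butyldimethylsilyl)oxy]-1-(3,4-dimethoxyphenyl)-4-methoxyocta-1,7-diyne (mixture of diastereomers) | COc1ccc(C#CC(O[Si](C)(C)C(C)(C)C)C(OC)CC(O[Si](C)(C)C(C)(C)C)C#C)cc1OC
A2 | alternative 1 | methoxyethyne | COC#C
A3 | alternative 1 | 1,4-bis[(tert-butyldimethylsilyl)oxy]-8-(3,4-dimethoxyphenyl)-2,6-dimethoxy-1,2,3,4-tetrahydronaphthalene (mixture of diastereomers) | COc1cc(-c2ccc(OC)c(OC)c2)c2c(c1)C(O[Si](C)(C)C(C)(C)C)CC(OC)C2O[Si](C)(C)C(C)(C)C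
A4 | alternative 2 | 7-(3,4-dimethoxyphenyl)-5-methoxy-3-(phenylsulfonyl)isobenzofuran-1(3H)-one (racemic) | O=C1OC(S(=O)(=O)c2ccccc2)c2cc(OC)cc(-c3ccc(OC)c(OC)c3)c12
A5 | alternative 2 | methyl 2-methoxyacrylate | C=C(OC)C(=O)OC
A6 | alternative 2 | methyl 8-(3,4-dimethoxyphenyl)-2,6-dimethoxy-1,4-dioxo-1,2,3,4-tetrahydronaphthalene-2-carboxylate (racemic) | COC(=O)C1(OC)CC(=O)c2cc(OC)cc(-c3ccc(OC)c(OC)c3)c2C1=O
A7 | alternative 3 | 7-(3,4-dimethoxyphenyl)-5-methoxyindan-1-one | O=C1CCc2cc(OC)cc(-c3ccc(OC)c(OC)c3)c12
A8 | alternative 3 | {[4-(3,4-dimethoxyphenyl)-6-methoxy-1H-inden-3-yl]oxy}trimethylsilane | C[Si](C)(C)OC1=CCc2cc(OC)cc(-c3ccc(OC)c(OC)c3)c12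
A9 | alternative 3 | 2-bromo-8-(3,4-dimethoxyphenyl)-6-methoxynaphthalen-1-ol | Oc1c(Br)ccc2cc(OC)cc(-c3ccc(OC)c(OC)c3)c12
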